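**Retrosynthetic overview**
- The quinone is made last, from ring B, by para-oxygenation of a 3'-hydroxy-2',4'-dimethoxyphenyl flavone (phenol to para-quinone, as presumed in nature).
- That phenol comes from its 3'-O-benzyl, 5-O-methyl flavone by a single Lewis-acid unmasking.
- Ring C is closed in one pot along the chalcone → flavanone → flavone line (aldol condensation, oxa-Michael closure, dehydrogenation). The partners are an ω-methoxy-2-hydroxyacetophenone, which already carries the C3 methoxyl, and a benzaldehyde.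
- The ketone comes from 3,5-dimethoxyphenol and methoxyacetic acid; the aldehyde from 2,6-dimethoxyphenol by benzylation and formylation.
- Ring order: rings A and B are bought as arenes, ring C is closed in the cascade, and ring B becomes the quinone in the final step.

Assumption: the SMILES holds no stereocentre and no stereo-defined double bond, so the target is one achiral compound and the aryl–quinone axis is taken as freely rotating.

**Route**

Step 1
Reactants: 1 3,5-dimethoxyphenol
Product: 3 1-(2-hydroxy-4,6-dimethoxyphenyl)-2-methoxyethan-1-one, via difluoroboron chelate 2 (not isolated)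
Conditions: MeOCH2CO2H (1.3 equiv), BF3·OEt2 (5 equiv, neat), 85 °C, 2 h; then H2O, 50 °C
Reagents that add atoms: methoxyacetic acid, COCC(=O)O
Why: Friedel–Crafts (Nencki-type) acylation of the activated phenol goes ortho to OH (both ortho positions are equivalent) because the product is trapped as the six-membered O–BF2–O chelate 2, which water then hydrolyses, and BF3 leaves the methyl ethers alone.

Step 2
Reactants: 4 2,6-dimethoxyphenol
Product: 5 2-(benzyloxy)-1,3-dimethoxybenzene
Conditions: BnBr (1.1 equiv), K2CO3 (1.5 equiv), DMF, 60 °C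
Reagents that add atoms: benzyl bromide, BrCc1ccccc1
Why: Williamson ether synthesis on an acidic phenol with a reactive benzylic halide.

Step 3
Reactants: 5 2-(benzyloxy)-1,3-dimethoxybenzene
Product: 7 3-(benzyloxy)-2,4-dimethoxybenzaldehyde, via aryl iminium chloride 6 (not isolated)
Conditions: POCl3 (1.5 equiv), DMF, 0 → 75 °C; then H2O, 50 °C
Reagents that add atoms: N,N-dimethylformamide, CN(C)C=O; water, O
Why: Vilsmeier–Haack formylation goes para to one OMe and ortho to the other, as with 1,2,3-trimethoxybenzene, because the central benzyloxy group is twisted out of conjugation and activates its own para position poorly.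

Step 4
Reactants: 3 1-(2-hydroxy-4,6-dimethoxyphenyl)-2-methoxyethan-1-one; 7 3-(benzyloxy)-2,4-dimethoxybenzaldehyde
Product: 10 2-[3-(benzyloxy)-2,4-dimethoxyphenyl]-3,5,7-trimethoxy-4H-chromen-4-one, via (Z)-α-methoxychalcone 8 (not isolated), via trans-3-methoxyflavanone 9 (not isolated)
Conditions: pyrrolidine (0.5 equiv), DMSO, 80 °C until 7 is consumed; then I2 (0.1 equiv), 130 °C
Reagents that add atoms: none
Why: Proposed new method: pyrrolidine condenses 3 with 7 (iminium-activated Claisen–Schmidt) to chalcone 8, whose phenol closes by 6-endo oxa-Michael addition to racemic trans flavanone 9, and catalytic I2 (added only after the condensation so that it does not oxidise ketone 3) then iodinates the C3 enol ether and expels HI, which DMSO reoxidises, so that both transient stereocentres and the alkene geometry are erased; the closest known chemistry is the amine/I2/DMSO domino aldol–Michael–dehydrogenation of 2-hydroxyacetophenones with aryl aldehydes and the I2/DMSO oxidative cyclisation of 2'-hydroxychalcones, here extended to an α-methoxy ketone.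

Step 5
Reactants: 10 2-[3-(benzyloxy)-2,4-dimethoxyphenyl]-3,5,7-trimethoxy-4H-chromen-4-one
Product: 12 5-hydroxy-2-(3-hydroxy-2,4-dimethoxyphenyl)-3,7-dimethoxy-4H-chromen-4-one, via bis(dichloroboryl) aryloxide 11 (not isolated)
Conditions: BCl3 (4 equiv), C6HMe5 (3 equiv), CH2Cl2, −78 → 0 °C; then H2O, 0 °C → rt
Reagents that add atoms: none
Why: BCl3 with pentamethylbenzene as benzyl-cation scavenger cleaves the aryl benzyl ether at −78 °C, and on warming the boron held between the C4 carbonyl and the peri 5-OMe cleaves that one methyl ether (chelation-controlled demethylation), while the 3-OMe (five-membered chelate) and the other aryl methyl ethers react more slowly.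

Step 6
Reactants: 12 5-hydroxy-2-(3-hydroxy-2,4-dimethoxyphenyl)-3,7-dimethoxy-4H-chromen-4-one
Product: 13 2-(5-hydroxy-3,7-dimethoxy-4-oxo-4H-chromen-2-yl)-3,5-dimethoxycyclohexa-2,5-diene-1,4-dione (CNP0259413.0)
Conditions: (KSO3)2NO (2.5 equiv), KH2PO4 buffer pH 6, acetone–H2O, 0 °C → rt
Reagents that add atoms: potassium nitrosodisulfonate, [K+].[K+].[O]N(S(=O)(=O)[O-])S(=O)(=O)[O-]
Why: Teuber oxidation, in which the electron-rich, non-chelated 2,6-dimethoxyphenol of ring B gives a phenoxyl radical that a second nitroxyl traps at its only free ortho/para carbon (para, C6') to give the para-quinone, while the 5-OH, hydrogen-bonded to the C4 carbonyl on electron-poor ring A, reacts far more slowly; no stereocentre is formed.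

**Compound list**

1 | 3,5-dimethoxyphenol | COc1cc(O)cc(OC)c1 | starting material
2 | difluoroboron chelate of ketone 3 (BF2 bridging the phenolate O and the ketone O; 2,2-difluoro-5,7-dimethoxy-4-(methoxymethyl)-1,3,2-benzodioxaborinine) | COCC1=[O+][B-](F)(F)Oc2cc(OC)cc(OC)c12 | intermediate
3 | 1-(2-hydroxy-4,6-dimethoxyphenyl)-2-methoxyethan-1-one | COCC(=O)c1c(O)cc(OC)cc1OC | intermediate
4 | 2,6-dimethoxyphenol | COc1cccc(OC)c1O | starting material
5 | 2-(benzyloxy)-1,3-dimethoxybenzene | COc1cccc(OC)c1OCc1ccccc1 | intermediate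
6 | N-{[3-(benzyloxy)-2,4-dimethoxyphenyl]methylidene}-N-methylmethanaminium chloride | C[N+](C)=Cc1ccc(OC)c(OCc2ccccc2)c1OC.[Cl-] | intermediate
7 | 3-(benzyloxy)-2,4-dimethoxybenzaldehyde | O=Cc1ccc(OC)c(OCc2ccccc2)c1OC | intermediate
8 | (Z)-3-[3-(benzyloxy)-2,4-dimethoxyphenyl]-1-(2-hydroxy-4,6-dimethoxyphenyl)-2-methoxyprop-2-en-1-one | CO/C(=C\c1ccc(OC)c(OCc2ccccc2)c1OC)C(=O)c1c(O)cc(OC)cc1OC | intermediate
9 | trans-2-[3-(benzyloxy)-2,4-dimethoxyphenyl]-3,5,7-trimethoxy-2,3-dihydro-4H-chromen-4-one, racemic, (2R,3R) enantiomer drawn | COc1cc(OC)c2c(c1)O[C@H](c1ccc(OC)c(OCc3ccccc3)c1OC)[C@@H](OC)C2=O | intermediate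
10 | 2-[3-(benzyloxy)-2,4-dimethoxyphenyl]-3,5,7-trimethoxy-4H-chromen-4-one | COc1cc(OC)c2c(c1)oc(-c1ccc(OC)c(OCc3ccccc3)c1OC)c(OC)c2=O | intermediate
11 | 5-O,3'-O-bis(dichloroboryl) derivative of 12 (drawn without the O→B dative bond from the C4 carbonyl) | COc1cc(OB(Cl)Cl)c2c(c1)oc(-c1ccc(OC)c(OB(Cl)Cl)c1OC)c(OC)c2=O | intermediate
12 | 5-hydroxy-2-(3-hydroxy-2,4-dimethoxyphenyl)-3,7-dimethoxy-4H-chromen-4-one | COc1cc(O)c2c(c1)oc(-c1ccc(OC)c(O)c1OC)c(OC)c2=O | intermediate
13 | 2-(5-hydroxy-3,7-dimethoxy-4-oxo-4H-chromen-2-yl)-3,5-dimethoxycyclohexa-2,5-diene-1,4-dione | COC1=CC(=O)C(c2oc3cc(OC)cc(O)c3c(=O)c2OC)=C(OC)C1=O | target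

**Count**

Total steps: 6. Longest linear sequence: 5 steps (4 → 5 → 7 → 10 → 12 → 13).

**Steps most likely to fail, with fallbacks**

Step 4 (one-pot closure of ring C). Two hindered partners may condense slowly, and I2/DMSO can oxidise unreacted ketone 3. The fallback sets out from 7 and comes back at 10; the C3 oxygen is put in during the oxidative ring closure and is no longer carried in with the ketone. Aldehyde 7 is condensed with purchased 1-(2-hydroxy-4,6-dimethoxyphenyl)ethan-1-one (KOH, EtOH, rt) to the isolated chalcone (E)-3-[3-(benzyloxy)-2,4-dimethoxyphenyl]-1-(2-hydroxy-4,6-dimethoxyphenyl)prop-2-en-1-one F1. Alkaline H2O2 (NaOH, MeOH, 0 °C → rt; Algar–Flynn–Oyamada reaction) closes ring C through the racemic trans dihydroflavonol 2-[3-(benzyloxy)-2,4-dimethoxyphenyl]-3-hydroxy-5,7-dimethoxy-2,3-dihydro-4H-chromen-4-one F2 (not isolated) to the flavonol 2-[3-(benzyloxy)-2,4-dimethoxyphenyl]-3-hydroxy-5,7-dimethoxy-4H-chromen-4-one F3. MeI and K2CO3 in acetone then methylate the 3-OH to give 10. The known hazard of this fallback is aurone formation from 6'-methoxychalcones.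

Step 6 (radical para-oxygenation). The nitroxyl may attack the 5-hydroxy ring A or react sluggishly next to the bulky chromone. The fallback sets out from 12 and comes back at 13; it replaces radical oxygenation by electrophilic para-nitrosation followed by reduction and oxidation. NaNO2 in AcOH–EtOH–H2O at 0 °C nitrosates the ring B phenol at C6' to give 5-hydroxy-2-(3-hydroxy-2,4-dimethoxy-6-nitrosophenyl)-3,7-dimethoxy-4H-chromen-4-one F4 (tautomer of the quinone monooxime). Na2S2O4 in aqueous EtOH reduces it to the para-aminophenol 2-(6-amino-3-hydroxy-2,4-dimethoxyphenyl)-5-hydroxy-3,7-dimethoxy-4H-chromen-4-one F5. FeCl3 in dilute HCl oxidises this to the quinone imine 5-hydroxy-2-(6-imino-2,4-dimethoxy-3-oxocyclohexa-1,4-dien-1-yl)-3,7-dimethoxy-4H-chromen-4-one F6 (not isolated), which hydrolyses in the same flask to 13.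

Step 5 (one Lewis acid meeting six O-alkyl groups). BCl3 may also cleave the 3-OMe or a ring B OMe. The fallback sets out from 3 and comes back at 12; the peri oxygen is carried as a benzyl ether, so the late unmasking is a neutral hydrogenolysis and the only Lewis-acid demethylation is done on the simple ketone. AlCl3 in PhCl at 80 °C cleaves the second ortho OMe of 3 to give 1-(2,6-dihydroxy-4-methoxyphenyl)-2-methoxyethan-1-one F7. BnBr (1.0 equiv) and K2CO3 in acetone benzylate one of its two equivalent hydroxyls to give 1-[2-(benzyloxy)-6-hydroxy-4-methoxyphenyl]-2-methoxyethan-1-one F8. The conditions of step 4, applied to F8 and 7, run through the chalcone (Z)-1-[2-(benzyloxy)-6-hydroxy-4-methoxyphenyl]-3-[3-(benzyloxy)-2,4-dimethoxyphenyl]-2-methoxyprop-2-en-1-one F9 and the racemic flavanone trans-5-(benzyloxy)-2-[3-(benzyloxy)-2,4-dimethoxyphenyl]-3,7-dimethoxy-2,3-dihydro-4H-chromen-4-one F10 (neither isolated) to the flavone 5-(benzyloxy)-2-[3-(benzyloxy)-2,4-dimethoxyphenyl]-3,7-dimethoxy-4H-chromen-4-one F11. H2 over Pd/C in EtOAc removes both benzyl groups and gives 12.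

**Further compounds**

F1 | step 4 | (E)-3-[3-(benzyloxy)-2,4-dimethoxyphenyl]-1-(2-hydroxy-4,6-dimethoxyphenyl)prop-2-en-1-one | COc1cc(O)c(C(=O)/C=C/c2ccc(OC)c(OCc3ccccc3)c2OC)c(OC)c1
F2 | step 4 | trans-2-[3-(benzyloxy)-2,4-dimethoxyphenyl]-3-hydroxy-5,7-dimethoxy-2,3-dihydro-4H-chromen-4-one, racemic, (2R,3R) enantiomer drawn | COc1cc(OC)c2c(c1)O[C@H](c1ccc(OC)c(OCc3ccccc3)c1OC)[C@@H](O)C2=O
F3 | step 4 | 2-[3-(benzyloxy)-2,4-dimethoxyphenyl]-3-hydroxy-5,7-dimethoxy-4H-chromen-4-one | COc1cc(OC)c2c(c1)oc(-c1ccc(OC)c(OCc3ccccc3)c1OC)c(O)c2=O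
F4 | step 6 | 5-hydroxy-2-(3-hydroxy-2,4-dimethoxy-6-nitrosophenyl)-3,7-dimethoxy-4H-chromen-4-one | COc1cc(O)c2c(c1)oc(-c1c(N=O)cc(OC)c(O)c1OC)c(OC)c2=O
F5 | step 6 | 2-(6-amino-3-hydroxy-2,4-dimethoxyphenyl)-5-hydroxy-3,7-dimethoxy-4H-chromen-4-one | COc1cc(O)c2c(c1)oc(-c1c(N)cc(OC)c(O)c1OC)c(OC)c2=O
F6 | step 6 | 5-hydroxy-2-(6-imino-2,4-dimethoxy-3-oxocyclohexa-1,4-dien-1-yl)-3,7-dimethoxy-4H-chromen-4-one | COC1=CC(=N)C(c2oc3cc(OC)cc(O)c3c(=O)c2OC)=C(OC)C1=O
F7 | step 5 | 1-(2,6-dihydroxy-4-methoxyphenyl)-2-methoxyethan-1-one | COCC(=O)c1c(O)cc(OC)cc1O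
F8 | step 5 | 1-[2-(benzyloxy)-6-hydroxy-4-methoxyphenyl]-2-methoxyethan-1-one | COCC(=O)c1c(O)cc(OC)cc1OCc1ccccc1
F9 | step 5 | (Z)-1-[2-(benzyloxy)-6-hydroxy-4-methoxyphenyl]-3-[3-(benzyloxy)-2,4-dimethoxyphenyl]-2-methoxyprop-2-en-1-one | CO/C(=C\c1ccc(OC)c(OCc2ccccc2)c1OC)C(=O)c1c(O)cc(OC)cc1OCc1ccccc1
F10 | step 5 | trans-5-(benzyloxy)-2-[3-(benzyloxy)-2,4-dimethoxyphenyl]-3,7-dimethoxy-2,3-dihydro-4H-chromen-4-one, racemic, (2R,3R) enantiomer drawn | COc1cc(OCc2ccccc2)c2c(c1)O[C@H](c1ccc(OC)c(OCc3ccccc3)c1OC)[C@@H](OC)C2=O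
F11 | step 5 | 5-(benzyloxy)-2-[3-(benzyloxy)-2,4-dimethoxyphenyl]-3,7-dimethoxy-4H-chromen-4-one | COc1cc(OCc2ccccc2)c2c(c1)oc(-c1ccc(OC)c(OCc3ccccc3)c1OC)c(OC)c2=O
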